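Compound numbers follow the order of the steps below. Atom labels: chromene O1, C2–C4, C4a, C5–C8, C8a; chain C1'–C6' from C2 outwards; carbocycle C1''–C6''.

## Analysis of the target

Target 25 is a 2H-chromen-6-ol (benzene ring A fused to pyran ring B) whose quaternary C2 carries a methyl group and a six-carbon chain C1'–C6' with one trisubstituted (E)-alkene at C3'=C4'; the chain ends at C1'' of a 2,6,6-trimethylcyclohex-2-ene (ring C). The two stereocentres, C2 (S) and C1'' (S), lie seven bonds apart, so neither can steer the other. Each must therefore be set in absolute terms in its own fragment, and any shortfall in either half reappears as a diastereomer that will be hard to remove. The para-alkoxyphenol is prone to air oxidation, and the 2H-chromene is a tertiary allylic aryl ether that ionises with acid, opens reversibly to an ortho-quinone methide on heating or irradiation (which would erase C2), and has a styrene-like C3=C4 that strong reductants attack. Acid can also move the ring C alkene to the tetrasubstituted C1''=C2'' position, which destroys C1''. The hard part is C1'': a lone CH stereocentre on a carbocycle, held between the gem-dimethyl carbon C6'' and the alkene carbon C2'', with the alkene fixed at C2''=C3''; cation–olefin cyclisation would give mixtures of alkene positions and no absolute control. The strategy reads ring C as a cycloadduct: the alkene C2''=C3'' flanked by C1'' and C4'' is the retron for joining a 1,2-disubstituted butadiene (C1''–C4'') to a two-carbon unit (C5''–C6''), with the gem-dimethyl carbon arising from an enal α-carbon whose formyl group is later reduced to methyl.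

## Retrosynthetic reasoning

25 from 24. The free phenol is uncovered last. In 24 the C6 oxygen is a triisopropylsilyl ether, which comes off under neutral, cold conditions that spare the chromene and all three alkenes.

24 from 10 and 21 (through 22 and 23). The C5'–C6' bond is cut because it lies between the two stereocentres: each half then holds exactly one of them and is made on its own. C5' is allylic, so it serves as the electrophile in bromide 21. C6' is made nucleophilic by a phenylsulfonyl group in 10, deprotonated to 22. The forward sequence must alkylate a hindered carbanion to give 23 and then remove the sulfonyl group without reducing C3=C4.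

10 from 8 (through 9). The sulfone is traced to the primary alcohol 8 by thioether formation and sulfur oxidation. The oxidant has to ignore the ring C alkene.

8 from 5 (through 7 and 6). One methyl group of C6'' is rewritten as a formyl group. This costs a deoxygenation in the forward direction but turns ring C into the adduct of an enal, and it makes the configuration of the quaternary carbon irrelevant once the formyl group has become methyl.

5 from 3 and 4. The bonds C1''–C6'' and C4''–C5'' are cut together. No other pair of ring bonds gives a diene and a dienophile that are both simple, and this pair places the ring methyl on C2'' and the alkene at C2''=C3'' by construction. The forward reaction has to control orientation, endo/exo mode and enal face at once. It sets C1'' in the step that builds the ring.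

3 from 1 (through 2). The diene comes from the enynol 1 by semihydrogenation of the terminal alkyne and silylation. The (E) geometry that places the oxygenated carbon on the outside of the diene is already present in 1.

21 from 19 (through 20). The bromide comes from the allylic alcohol 20, and 20 from 19 by oxidation of the (E)-methyl group at the chain terminus. This lets 19 carry the unfunctionalised 4-methylpent-3-enyl chain of 11.

19 from 18. Ring B is opened at O1–C8a rather than at C2–O1. The C2–O bond then comes unchanged from a tertiary alcohol and C2 is never exposed to ionisation. The forward reaction is an intramolecular aryl etherification of an aryl bromide.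

18 from 14 and 16 (through 17). The C4–C4a bond is cut as an alkyne–aryl coupling. The iodide of 16 reacts ahead of the bromide kept for the etherification, and semihydrogenation of 17 gives the cis alkene that the ring closure needs.

14 from 11 (through 13 and 12). C2 is traced to C3 of the allylic alcohol 11. Asymmetric epoxidation sets it, and base-induced fragmentation of the epoxy chloride 13 turns C1–C2 of 11 into the terminal alkyne while the C3–O bond is kept.

16 from 15. The phenol is silylated at the outset so that the same group serves to the last step.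

## Alternatives that were turned down

All three alternatives are ways of making ring B. They compete with steps 12–14 of the chosen route, not with its key step, and each would still need a separate source of the ring C stereocentre.

Alternative 1: The benzene ring is disconnected at C4a–C8a, C5–C6 and C6–C7, with C6 coming from carbon monoxide, so that arene and pyran are formed together. In the forward direction the chromium vinylcarbene A2, whose alkoxy group is the C2 tertiary alkoxide with a (Z)-enyne arm, is warmed and should give the chromenol A1 by alkyne insertion, CO insertion and electrocyclisation. In its favour, two rings and the correct para-oxygenation pattern arise in one operation, the phenol needs no protecting group, and the tether fixes the orientation of the alkyne. On ring-forming economy it is stronger than the three steps the chosen route spends on ring B. Against it, A2 needs a tertiary alkoxy group on the carbene carbon, and that alkoxy carbon is the C2 stereocentre: the usual ways of placing an alkoxy group on such a carbene work poorly with tertiary alkoxides, or pass through a tertiary electrophile that would lose configuration. The tether also forces the alkyne to insert with its substituted carbon next to the carbene carbon, against the normal preference. The unsubstituted vinyl group makes the complex fragile, and chromium is used stoichiometrically. A1 still lacks the C5' functionality and says nothing about C1''. The chosen strategy gives up the one-step arene construction and in return places the risky step on C1''.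

Alternative 2: Ring B is disconnected at C4–C4a. The tertiary aryl propargyl ether A4 would be treated with Ph3PAuNTf2, the ortho carbon attacking the gold-activated alkyne terminus to give chromene A3. In its favour, the closure is catalytic and runs at room temperature, so thermal opening of the chromene is no concern, and the para-substituted arene has two equivalent ortho positions. The closure itself is milder than the palladium etherification of the chosen route. Against it, A4 joins an electron-rich aryl oxygen to a fully substituted propargylic stereocentre. Nucleophilic aromatic substitution is not available on so electron-rich a ring, and substitution at the propargylic carbon runs through planar intermediates that erase configuration, so the real difficulty is moved into the precursor. The same ether can ionise under the cationic gold catalyst. A3 carries only a two-carbon arm, so four carbons including the (E)-trisubstituted alkene must still be added in several further steps. The chosen route avoids this by forming the aryl–oxygen bond on a tertiary alcohol whose C–O bond is never broken, and by bringing the whole chain in with 11.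

Alternative 3: Ring B is disconnected at C3=C4. The diene A6, a 2-vinylaryl ether of an (S)-tertiary allylic alcohol, would be closed with second-generation Grubbs catalyst to the bromochromene A5 with loss of a two-carbon alkene. In its favour, metathesis is neutral and tolerant, and A6 is quickly reached because an ortho carbonyl group can activate the arene for ether formation and then become the vinyl group. In step count to the chromene it is shorter than the chosen route. Against it, A6 holds a third alkene, the trisubstituted one of the side chain, in a 1,6-relationship to the C2 vinyl group. Closure of a five-membered ring between these two, with loss of the chain terminus, is a known and fast reaction of this motif and competes with the wanted six-ring closure. The bromine of A5 must later be exchanged for the hydroxyl group, and the tertiary allylic alcohol must still be obtained as a single enantiomer. The chosen ring closure has no competing alkene and carries the phenol oxygen from the first step.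

Key step: step 3

Assumption: the (S)-configured catalyst is taken to leave open the enal face predicted by the accepted binding model for 2-substituted acroleins (formyl C–H···O contact, s-trans enal stacked over a phenyl group), and the open-chain diene is taken to react with the formyl group endo.

## Route

Step 1
Reactants: 1 (E)-3-methylpent-2-en-4-yn-1-ol
Product: 2 (E)-3-methylpenta-2,4-dien-1-ol
Conditions: H2 (1 atm), Pd/CaCO3 poisoned with Pb(OAc)2 (Lindlar catalyst), quinoline, Et2O, 0 °C, stopped after 1 equiv of H2
Reagents that add atoms: none
Why: Lindlar semihydrogenation takes the terminal alkyne to a vinyl group and stops there on the poisoned palladium surface. The C2=C3 alkene is not touched, so its (E) geometry is carried into the diene.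

Step 2
Reactants: 2 (E)-3-methylpenta-2,4-dien-1-ol
Product: 3 (E)-tert-butyldimethyl[(3-methylpenta-2,4-dien-1-yl)oxy]silane
Conditions: TBSCl, imidazole, CH2Cl2, 0 °C to rt
Reagents that add atoms: tert-butyldimethylsilyl chloride, CC(C)(C)[Si](C)(C)Cl
Why: Routine silylation of a primary alcohol. It removes the free hydroxyl group that would bind the boron catalyst of step 3 and leaves a weakly basic, alkyl-like substituent on the diene terminus.

Step 3
Reactants: 3 (E)-tert-butyldimethyl[(3-methylpenta-2,4-dien-1-yl)oxy]silane; 4 methacrolein (2-methylprop-2-enal)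
Product: 5 (1S,2R)-2-{[tert-butyl(dimethyl)silyl]oxymethyl}-1,3-dimethylcyclohex-3-ene-1-carbaldehyde (formyl cis to the silyloxymethyl group)
Conditions: (S)-3,3-diphenyl-1-(2-methylphenyl)tetrahydro-1H,3H-pyrrolo[1,2-c][1,3,2]oxazaborole (20 mol%, from (S)-diphenyl(pyrrolidin-2-yl)methanol and tris(2-methylphenyl)boroxine), Tf2NH (18 mol%), 4 (3 equiv), CH2Cl2, −78 °C; Et3N quench
Reagents that add atoms: none
Why: The protonated oxazaborolidine is a cationic boron Lewis acid that binds the formyl oxygen of 4; a formyl C–H···O contact to the ring oxygen holds the enal s-trans over one phenyl group, so only the face turned away from it is open. Diene 3 adds to that face in a concerted but asynchronous [4+2] cycloaddition, suprafacial on both partners, in which the bond from the enal β-carbon to the unsubstituted diene terminus (C4''–C5'') runs ahead of the bond from the α-carbon to the substituted terminus (C1''–C6''). The six-membered ring is closed by the cycloaddition itself, the diene carbons becoming C1''–C4'' with the new alkene at C2''=C3''. The closest known reaction type is the oxazaborolidinium-catalysed enantioselective Diels–Alder reaction of 2-substituted acroleins with open-chain dienes. C6'' is set by the enal face the catalyst leaves open (the Re face at the α-carbon for the (S)-catalyst), and C1'' by that face together with the endo placement of the formyl group over the (E)-diene, which puts formyl and silyloxymethyl cis. Three selectivities are needed: the orientation in which C6'' bonds to C1'' is favoured by the terminal silyloxymethyl group, whose directing effect should outweigh that of the internal methyl group and grows as the Lewis acid polarises the enal; endo approach is expected because an open-chain diene has no bridging methylene to repel the α-methyl group, and the (E) geometry keeps the terminal substituent outside; face selection comes from the catalyst. Because C6'' is erased in step 4, any exo adduct must be removed here by chromatography, since it would end as the enantiomer at C1''.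

Step 4
Reactants: 5 (1S,2R)-2-{[tert-butyl(dimethyl)silyl]oxymethyl}-1,3-dimethylcyclohex-3-ene-1-carbaldehyde
Product: 7 tert-butyldimethyl{[(1S)-2,6,6-trimethylcyclohex-2-en-1-yl]methoxy}silane, via hydrazone 6 (not isolated)
Conditions: N2H4·H2O, EtOH, 80 °C; evaporation; KOtBu, DMSO, 25 °C
Reagents that add atoms: hydrazine, NN
Why: Wolff–Kishner reduction in its low-temperature form: the hydrazone of the non-enolisable aldehyde loses N2 under KOtBu in DMSO and the formyl group becomes methyl, so C6'' becomes a gem-dimethyl carbon and is no longer a stereocentre. The nitrogen atoms of hydrazine are present only in 6 and leave as N2. C1'' has no acidifying neighbour and is untouched; any silyl ether lost here is harmless because step 5 removes the group.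

Step 5
Reactants: 7 tert-butyldimethyl{[(1S)-2,6,6-trimethylcyclohex-2-en-1-yl]methoxy}silane
Product: 8 [(1S)-2,6,6-trimethylcyclohex-2-en-1-yl]methanol
Conditions: Bu4NF, THF, 0 °C to rt; water work-up
Reagents that add atoms: none
Why: Fluoride cleavage of a primary silyl ether. The conditions are not acidic, so the ring alkene stays at C2''=C3''.

Step 6
Reactants: 8 [(1S)-2,6,6-trimethylcyclohex-2-en-1-yl]methanol
Product: 9 ({[(1S)-2,6,6-trimethylcyclohex-2-en-1-yl]methyl}sulfanyl)benzene
Conditions: PhSSPh, n-Bu3P, pyridine, 60 °C
Reagents that add atoms: diphenyl disulfide, c1ccc(SSc2ccccc2)cc1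
Why: Redox condensation: the phosphine and disulfide turn the alcohol into an alkoxyphosphonium ion that thiolate displaces at the primary carbon. The β-branch slows but does not block this SN2 step, and C1'' is not involved.

Step 7
Reactants: 9 ({[(1S)-2,6,6-trimethylcyclohex-2-en-1-yl]methyl}sulfanyl)benzene
Product: 10 ({[(1S)-2,6,6-trimethylcyclohex-2-en-1-yl]methyl}sulfonyl)benzene
Conditions: (NH4)6Mo7O24·4H2O (10 mol%), 30% H2O2, EtOH, 0 °C to rt
Reagents that add atoms: hydrogen peroxide, OO
Why: Molybdate-catalysed peroxide oxidation takes sulfide to sulfone much faster than it epoxidises a trisubstituted alkene, so the ring alkene survives.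

Step 8
Reactants: 11 geraniol
Product: 12 [(2S,3S)-3-methyl-3-(4-methylpent-3-en-1-yl)oxiran-2-yl]methanol
Conditions: Ti(OiPr)4 (5 mol%), L-(+)-diethyl tartrate (7 mol%), t-BuOOH, 4 Å molecular sieves, CH2Cl2, −20 °C
Reagents that add atoms: tert-butyl hydroperoxide, CC(C)(C)OO
Why: Sharpless asymmetric epoxidation: the titanium tartrate complex binds the allylic hydroxyl group and delivers oxygen to one face of C2=C3 only, with the L-tartrate giving the (2S,3S) epoxide. C3 of 12 is the future C2 of the chromene, and the remote alkene has no directing hydroxyl and is left alone.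

Step 9
Reactants: 12 [(2S,3S)-3-methyl-3-(4-methylpent-3-en-1-yl)oxiran-2-yl]methanol
Product: 13 (2R,3S)-2-(chloromethyl)-3-methyl-3-(4-methylpent-3-en-1-yl)oxirane
Conditions: PPh3, CCl4, NaHCO3, 77 °C
Reagents that add atoms: tetrachloromethane, ClC(Cl)(Cl)Cl
Why: Appel chlorination of the primary alcohol under buffered, non-acidic conditions that keep the epoxide closed. The descriptor at C2 changes only because chlorine changes the priorities.

Step 10
Reactants: 13 (2R,3S)-2-(chloromethyl)-3-methyl-3-(4-methylpent-3-en-1-yl)oxirane
Product: 14 (3S)-3,7-dimethyloct-6-en-1-yn-3-ol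
Conditions: LiN(iPr)2 (3.3 equiv), THF, −78 to −20 °C; aq. NH4Cl
Reagents that add atoms: none
Why: Base-induced fragmentation of a 2,3-epoxy chloride: deprotonation next to chlorine opens the epoxide to a chlorovinyl alkoxide, and loss of HCl gives the terminal alkyne. The C3–O bond is never broken, so the tertiary carbinol keeps the configuration set in step 8.

Step 11
Reactants: 15 4-bromo-3-iodophenol
Product: 16 (4-bromo-3-iodophenoxy)tri(propan-2-yl)silane
Conditions: TIPSCl, imidazole, DMF, rt
Reagents that add atoms: chlorotri(propan-2-yl)silane, CC(C)[Si](Cl)(C(C)C)C(C)C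
Why: Routine silylation of a phenol. The bulky silyl ether withstands the amine, carbonate and organolithium conditions that follow and is removed by fluoride at the end.

Step 12
Reactants: 14 (3S)-3,7-dimethyloct-6-en-1-yn-3-ol; 16 (4-bromo-3-iodophenoxy)tri(propan-2-yl)silane
Product: 17 (3S)-1-{2-bromo-5-[tri(propan-2-yl)silyloxy]phenyl}-3,7-dimethyloct-6-en-1-yn-3-ol
Conditions: PdCl2(PPh3)2 (2 mol%), CuI (4 mol%), Et3N, THF, rt
Reagents that add atoms: none
Why: Sonogashira coupling. At room temperature zerovalent palladium inserts into the C–I bond and leaves the C–Br bond, so the alkyne is attached at the future C4a and the bromide stays at the future C8a.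

Step 13
Reactants: 17 (3S)-1-{2-bromo-5-[tri(propan-2-yl)silyloxy]phenyl}-3,7-dimethyloct-6-en-1-yn-3-ol
Product: 18 (1Z,3S)-1-{2-bromo-5-[tri(propan-2-yl)silyloxy]phenyl}-3,7-dimethylocta-1,6-dien-3-ol
Conditions: H2 (1 atm), Pd/CaCO3 poisoned with Pb(OAc)2 (Lindlar catalyst), quinoline, EtOAc, rt
Reagents that add atoms: none
Why: Syn addition of hydrogen on the poisoned catalyst gives the (Z)-alkene, which places the tertiary hydroxyl group beside the aryl bromide. The trisubstituted alkene and the C–Br bond are not reduced under these conditions.

Step 14
Reactants: 18 (1Z,3S)-1-{2-bromo-5-[tri(propan-2-yl)silyloxy]phenyl}-3,7-dimethylocta-1,6-dien-3-ol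
Product: 19 {[(2S)-2-methyl-2-(4-methylpent-3-en-1-yl)-2H-chromen-6-yl]oxy}tri(propan-2-yl)silane
Conditions: Pd(OAc)2 (5 mol%), racemic 2-(di-tert-butylphosphanyl)-1,1'-binaphthyl (6 mol%), Cs2CO3, toluene, 70 °C, in the dark
Reagents that add atoms: none
Why: Intramolecular aryl etherification of the Buchwald–Hartwig type: oxidative addition of the aryl bromide to zerovalent palladium, exchange of bromide for the tertiary alkoxide and C–O reductive elimination close ring B as a six-membered ring. The tertiary alkoxide has no β-hydrogen to lose and its C–O bond is not broken, so C2 keeps its configuration; the moderate temperature and exclusion of light guard against electrocyclic opening of the chromene.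

Step 15
Reactants: 19 {[(2S)-2-methyl-2-(4-methylpent-3-en-1-yl)-2H-chromen-6-yl]oxy}tri(propan-2-yl)silane
Product: 20 (2E)-2-methyl-5-{(2S)-2-methyl-6-[tri(propan-2-yl)silyloxy]-2H-chromen-2-yl}pent-2-en-1-ol
Conditions: SeO2 (30 mol%), t-BuOOH (70% aq.), salicylic acid (10 mol%), CH2Cl2, rt, stopped at partial conversion
Reagents that add atoms: tert-butyl hydroperoxide, CC(C)(C)OO
Why: Selenium dioxide allylic oxidation (ene reaction, then [2,3]-sigmatropic shift) attacks the (E)-methyl group of a trisubstituted chain terminus and gives the (E)-allylic alcohol. The new oxygen atom comes from t-BuOOH, which keeps the catalytic SeO2 in its oxidised form. The chromene alkene has no allylic hydrogen and is not a substrate.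

Step 16
Reactants: 20 (2E)-2-methyl-5-{(2S)-2-methyl-6-[tri(propan-2-yl)silyloxy]-2H-chromen-2-yl}pent-2-en-1-ol
Product: 21 {[(2S)-2-[(3E)-5-bromo-4-methylpent-3-en-1-yl]-2-methyl-2H-chromen-6-yl]oxy}tri(propan-2-yl)silane
Conditions: CBr4, PPh3, CH2Cl2, 0 °C
Reagents that add atoms: tetrabromomethane, BrC(Br)(Br)Br
Why: Appel bromination of a primary allylic alcohol under neutral conditions. Displacement at the primary carbon keeps the alkene in place and (E).

Step 17
Reactants: 10 ({[(1S)-2,6,6-trimethylcyclohex-2-en-1-yl]methyl}sulfonyl)benzene; 21 {[(2S)-2-[(3E)-5-bromo-4-methylpent-3-en-1-yl]-2-methyl-2H-chromen-6-yl]oxy}tri(propan-2-yl)silane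
Product: 23 {[(2S)-2-[(3E)-6-(benzenesulfonyl)-4-methyl-6-[(1S)-2,6,6-trimethylcyclohex-2-en-1-yl]hex-3-en-1-yl]-2-methyl-2H-chromen-6-yl]oxy}tri(propan-2-yl)silane (both epimers at the sulfonyl-bearing carbon), via lithiated sulfone 22 (not isolated)
Conditions: n-BuLi (1.05 equiv), THF–DMPU, −78 °C; then 21, −78 to −30 °C
Reagents that add atoms: none
Why: Alkylation of an α-sulfonyl carbanion with a primary allylic bromide forms the C5'–C6' bond by direct SN2 displacement. The new centre at C6' is of no consequence because the sulfonyl group is removed next, and neither C1'' nor C2 is acidic under these conditions.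

Step 18
Reactants: 23 {[(2S)-2-[(3E)-6-(benzenesulfonyl)-4-methyl-6-[(1S)-2,6,6-trimethylcyclohex-2-en-1-yl]hex-3-en-1-yl]-2-methyl-2H-chromen-6-yl]oxy}tri(propan-2-yl)silane
Product: 24 {[(2S)-2-methyl-2-{(3E)-4-methyl-6-[(1S)-2,6,6-trimethylcyclohex-2-en-1-yl]hex-3-en-1-yl}-2H-chromen-6-yl]oxy}tri(propan-2-yl)silane
Conditions: 6% Na(Hg), Na2HPO4, MeOH–THF, −20 to 0 °C
Reagents that add atoms: none
Why: Reductive desulfonylation by electron transfer: the aryl sulfone accepts electrons, sulfinate leaves, and the carbanion is protonated by methanol. Buffered amalgam at low temperature is a much weaker reductant than dissolving alkali metal and should not reach the electron-rich styrene-like C3=C4.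

Step 19
Reactants: 24 {[(2S)-2-methyl-2-{(3E)-4-methyl-6-[(1S)-2,6,6-trimethylcyclohex-2-en-1-yl]hex-3-en-1-yl}-2H-chromen-6-yl]oxy}tri(propan-2-yl)silane
Product: 25 (2S)-2-methyl-2-{(3E)-4-methyl-6-[(1S)-2,6,6-trimethylcyclohex-2-en-1-yl]hex-3-en-1-yl}-2H-chromen-6-ol (target)
Conditions: Bu4NF, THF, 0 °C, under argon, in the dark; water work-up
Reagents that add atoms: none
Why: Fluoride cleaves the aryl silyl ether quickly at 0 °C. Nothing acidic, oxidising or hot touches the chromene or the alkenes, so both stereocentres reach the target unchanged.

## Compound list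

1 | (E)-3-methylpent-2-en-4-yn-1-ol | C#C/C(C)=C/CO | starting material
2 | (E)-3-methylpenta-2,4-dien-1-ol | C=C/C(C)=C/CO | intermediate
3 | (E)-tert-butyldimethyl[(3-methylpenta-2,4-dien-1-yl)oxy]silane | C=C/C(C)=C/CO[Si](C)(C)C(C)(C)C | intermediate
4 | methacrolein (2-methylprop-2-enal) | CC(=C)C=O | starting material
5 | (1S,2R)-2-{[tert-butyl(dimethyl)silyl]oxymethyl}-1,3-dimethylcyclohex-3-ene-1-carbaldehyde | CC1=CCC[C@](C)(C=O)[C@@H]1CO[Si](C)(C)C(C)(C)C | intermediate
6 | hydrazone of 5, tert-butyl{[(1R,6S)-6-(hydrazinylidenemethyl)-2,6-dimethylcyclohex-2-en-1-yl]methoxy}dimethylsilane | CC1=CCC[C@](C)(C=NN)[C@@H]1CO[Si](C)(C)C(C)(C)C | intermediate (not isolated)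
7 | tert-butyldimethyl{[(1S)-2,6,6-trimethylcyclohex-2-en-1-yl]methoxy}silane | CC1=CCCC(C)(C)[C@@H]1CO[Si](C)(C)C(C)(C)C | intermediate
8 | [(1S)-2,6,6-trimethylcyclohex-2-en-1-yl]methanol | CC1=CCCC(C)(C)[C@@H]1CO | intermediate
9 | ({[(1S)-2,6,6-trimethylcyclohex-2-en-1-yl]methyl}sulfanyl)benzene | CC1=CCCC(C)(C)[C@@H]1CSc1ccccc1 | intermediate
10 | ({[(1S)-2,6,6-trimethylcyclohex-2-en-1-yl]methyl}sulfonyl)benzene | CC1=CCCC(C)(C)[C@@H]1CS(=O)(=O)c1ccccc1 | intermediate
11 | geraniol, (2E)-3,7-dimethylocta-2,6-dien-1-ol | CC(C)=CCC/C(C)=C/CO | starting material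
12 | [(2S,3S)-3-methyl-3-(4-methylpent-3-en-1-yl)oxiran-2-yl]methanol | CC(C)=CCC[C@]1(C)O[C@H]1CO | intermediate
13 | (2R,3S)-2-(chloromethyl)-3-methyl-3-(4-methylpent-3-en-1-yl)oxirane | CC(C)=CCC[C@]1(C)O[C@H]1CCl | intermediate
14 | (3S)-3,7-dimethyloct-6-en-1-yn-3-ol | CC(C)=CCC[C@](C)(O)C#C | intermediate
15 | 4-bromo-3-iodophenol | Oc1ccc(Br)c(I)c1 | starting material
16 | (4-bromo-3-iodophenoxy)tri(propan-2-yl)silane | CC(C)[Si](Oc1ccc(Br)c(I)c1)(C(C)C)C(C)C | intermediate
17 | (3S)-1-{2-bromo-5-[tri(propan-2-yl)silyloxy]phenyl}-3,7-dimethyloct-6-en-1-yn-3-ol | CC(C)=CCC[C@](C)(O)C#Cc1cc(O[Si](C(C)C)(C(C)C)C(C)C)ccc1Br | intermediate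
18 | (1Z,3S)-1-{2-bromo-5-[tri(propan-2-yl)silyloxy]phenyl}-3,7-dimethylocta-1,6-dien-3-ol | CC(C)=CCC[C@](C)(O)/C=C\c1cc(O[Si](C(C)C)(C(C)C)C(C)C)ccc1Br | intermediate
19 | {[(2S)-2-methyl-2-(4-methylpent-3-en-1-yl)-2H-chromen-6-yl]oxy}tri(propan-2-yl)silane | CC(C)=CCC[C@@]1(C)C=Cc2cc(O[Si](C(C)C)(C(C)C)C(C)C)ccc2O1 | intermediate
20 | (2E)-2-methyl-5-{(2S)-2-methyl-6-[tri(propan-2-yl)silyloxy]-2H-chromen-2-yl}pent-2-en-1-ol | OC/C(C)=C/CC[C@@]1(C)C=Cc2cc(O[Si](C(C)C)(C(C)C)C(C)C)ccc2O1 | intermediate
21 | {[(2S)-2-[(3E)-5-bromo-4-methylpent-3-en-1-yl]-2-methyl-2H-chromen-6-yl]oxy}tri(propan-2-yl)silane | BrC/C(C)=C/CC[C@@]1(C)C=Cc2cc(O[Si](C(C)C)(C(C)C)C(C)C)ccc2O1 | intermediate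
22 | lithiated sulfone, [(benzenesulfonyl){(1S)-2,6,6-trimethylcyclohex-2-en-1-yl}methyl]lithium | CC1=CCCC(C)(C)[C@@H]1C([Li])S(=O)(=O)c1ccccc1 | intermediate (not isolated)
23 | {[(2S)-2-[(3E)-6-(benzenesulfonyl)-4-methyl-6-[(1S)-2,6,6-trimethylcyclohex-2-en-1-yl]hex-3-en-1-yl]-2-methyl-2H-chromen-6-yl]oxy}tri(propan-2-yl)silane, both epimers at the sulfonyl-bearing carbon | CC1=CCCC(C)(C)[C@@H]1C(C/C(C)=C/CC[C@@]2(C)C=Cc3cc(O[Si](C(C)C)(C(C)C)C(C)C)ccc3O2)S(=O)(=O)c1ccccc1 | intermediate
24 | {[(2S)-2-methyl-2-{(3E)-4-methyl-6-[(1S)-2,6,6-trimethylcyclohex-2-en-1-yl]hex-3-en-1-yl}-2H-chromen-6-yl]oxy}tri(propan-2-yl)silane | CC1=CCCC(C)(C)[C@@H]1CC/C(C)=C/CC[C@@]1(C)C=Cc2cc(O[Si](C(C)C)(C(C)C)C(C)C)ccc2O1 | intermediate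
25 | (2S)-2-methyl-2-{(3E)-4-methyl-6-[(1S)-2,6,6-trimethylcyclohex-2-en-1-yl]hex-3-en-1-yl}-2H-chromen-6-ol | CC1=CCCC(C)(C)[C@@H]1CC/C(C)=C/CC[C@@]1(C)C=Cc2cc(O)ccc2O1 | target

## Step count and least certain steps

Total: 19 steps. Longest linear sequence: 11 steps (from 11 through steps 8–10 and 12–19). The ring C branch takes 7 steps to sulfone 10 and the arene branch 1 step to 16.

Step 3 (key step). Three things can leak.
- Orientation: the internal methyl group of 3 favours bonding of the enal β-carbon to the substituted terminus, the opposite of what is needed, and only the terminal substituent and the Lewis acid argue the other way.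
- Endo/exo mode: exo leakage converts directly into loss of enantiomeric purity at C1'' once C6'' is erased.
- Silyl ether: the strong Lewis acid may ionise or cleave the allylic silyl ether.

If only the facial sense proves opposite to the model, the (R)-catalyst is used.

The fallback sets out from dienol 2 and comes back at alcohol 8. It ties the two partners together so that orientation and mode are no longer open. Dienol 2 and methyl acrylate are assembled on a mixed magnesium–zinc 1,1'-bi-2-naphtholate template (MeMgBr, Me2Zn, 1,1'-bi-2-naphthol, CH2Cl2), the antipode of the binaphthol being the one that leads to the (3aS,7aS) series. The alkoxide tether allows only the orientation in which the ester-bearing carbon bonds to C1'' and only the endo mode, and the adduct closes to the cis-fused lactone (3aS,7aS)-4-methyl-3a,6,7,7a-tetrahydro-2-benzofuran-1(3H)-one F1. Enolate methylation (LiN(iPr)2, MeI, THF, −78 °C) gives (3aR,7aS)-4,7a-dimethyl-3a,6,7,7a-tetrahydro-2-benzofuran-1(3H)-one F2. Reduction with iBu2AlH at −78 °C gives the lactol (3aR,7aS)-4,7a-dimethyl-1,3,3a,6,7,7a-hexahydro-2-benzofuran-1-ol F3. Huang–Minlon reduction (N2H4·H2O, KOH, diethylene glycol, 130 then 200 °C), by way of the hydrazone [(1R,6S)-6-(hydrazinylidenemethyl)-2,6-dimethylcyclohex-2-en-1-yl]methanol F4, gives 8.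

Step 18. Electron transfer may not stop at the sulfone: over-reduction of the styrene-like C3=C4 of the chromene, or incomplete cleavage if the amalgam is kept mild enough to spare it, are the likely failures, because the two reduction potentials are not far apart.

The fallback sets out from alcohol 8 and bromide 21 and comes back at 24. It replaces the phenyl sulfone by a heteroaryl sulfone that accepts electrons far more easily. Alcohol 8 is condensed with 2,2'-dipyridyl disulfide and n-Bu3P to 2-({[(1S)-2,6,6-trimethylcyclohex-2-en-1-yl]methyl}sulfanyl)pyridine F5. Oxidation as in step 7 gives 2-({[(1S)-2,6,6-trimethylcyclohex-2-en-1-yl]methyl}sulfonyl)pyridine F6. Lithiation (n-BuLi, THF, −78 °C) and alkylation with 21 give {[(2S)-2-[(3E)-4-methyl-6-(pyridin-2-ylsulfonyl)-6-[(1S)-2,6,6-trimethylcyclohex-2-en-1-yl]hex-3-en-1-yl]-2-methyl-2H-chromen-6-yl]oxy}tri(propan-2-yl)silane F7. F7 is cleaved with SmI2 in THF–MeOH at −78 °C, where aryl-conjugated alkenes are inert, to give 24.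

Step 17. The carbanion 22 sits next to a fully substituted ring position; slow alkylation would let proton transfer to the product, elimination of HBr from 21 or double alkylation compete.

The fallback sets out from alcohol 8 and bromide 21 and comes back at 24, with no sulfone at all. Alcohol 8 is brominated (CBr4, PPh3, CH2Cl2) to (6S)-6-(bromomethyl)-1,5,5-trimethylcyclohex-1-ene F8. F8 is converted with Mg in THF into {[(1S)-2,6,6-trimethylcyclohex-2-en-1-yl]methyl}magnesium bromide F9. F9 is coupled with 21 under Li2CuCl4 catalysis (THF, −20 °C), which favours direct displacement at the primary allylic carbon, to give 24.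

Step 14. Reductive elimination to form a C–O bond on an electron-rich arene is the slow step; loss of bromine by reduction, or fragmentation of the tertiary allylic alkoxide on palladium, may overtake it, and the temperature cannot be raised freely because of the chromene.

The fallback sets out from 18 and comes back at 19. It closes the ring at the chroman oxidation level, where this etherification is best established, and introduces C3=C4 afterwards. The cis alkene of 18 is reduced selectively with diimide (2-nitrobenzenesulfonohydrazide, Et3N, CH2Cl2, rt) to (3S)-1-{2-bromo-5-[tri(propan-2-yl)silyloxy]phenyl}-3,7-dimethyloct-6-en-3-ol F10. The same palladium etherification gives the chroman {[(2S)-2-methyl-2-(4-methylpent-3-en-1-yl)-3,4-dihydro-2H-chromen-6-yl]oxy}tri(propan-2-yl)silane F11. Dehydrogenation with DDQ (benzene, 80 °C) by hydride abstraction from the oxygen-activated benzylic C4 gives 19.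

## Further compounds

F1 | step 3 | (3aS,7aS)-4-methyl-3a,6,7,7a-tetrahydro-2-benzofuran-1(3H)-one | CC1=CCC[C@@H]2C(=O)OC[C@H]12
F2 | step 3 | (3aR,7aS)-4,7a-dimethyl-3a,6,7,7a-tetrahydro-2-benzofuran-1(3H)-one | CC1=CCC[C@]2(C)C(=O)OC[C@H]12
F3 | step 3 | (3aR,7aS)-4,7a-dimethyl-1,3,3a,6,7,7a-hexahydro-2-benzofuran-1-ol (both anomers) | CC1=CCC[C@]2(C)C(O)OC[C@H]12
F4 | step 3 | [(1R,6S)-6-(hydrazinylidenemethyl)-2,6-dimethylcyclohex-2-en-1-yl]methanol | CC1=CCC[C@](C)(C=NN)[C@@H]1CO
F5 | step 18 | 2-({[(1S)-2,6,6-trimethylcyclohex-2-en-1-yl]methyl}sulfanyl)pyridine | CC1=CCCC(C)(C)[C@@H]1CSc1ccccn1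
F6 | step 18 | 2-({[(1S)-2,6,6-trimethylcyclohex-2-en-1-yl]methyl}sulfonyl)pyridine | CC1=CCCC(C)(C)[C@@H]1CS(=O)(=O)c1ccccn1
F7 | step 18 | {[(2S)-2-[(3E)-4-methyl-6-(pyridin-2-ylsulfonyl)-6-[(1S)-2,6,6-trimethylcyclohex-2-en-1-yl]hex-3-en-1-yl]-2-methyl-2H-chromen-6-yl]oxy}tri(propan-2-yl)silane (both epimers at the sulfonyl-bearing carbon) | CC1=CCCC(C)(C)[C@@H]1C(C/C(C)=C/CC[C@@]2(C)C=Cc3cc(O[Si](C(C)C)(C(C)C)C(C)C)ccc3O2)S(=O)(=O)c1ccccn1
F8 | step 17 | (6S)-6-(bromomethyl)-1,5,5-trimethylcyclohex-1-ene | CC1=CCCC(C)(C)[C@@H]1CBr
F9 | step 17 | {[(1S)-2,6,6-trimethylcyclohex-2-en-1-yl]methyl}magnesium bromide | CC1=CCCC(C)(C)[C@@H]1C[Mg]Br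
F10 | step 14 | (3S)-1-{2-bromo-5-[tri(propan-2-yl)silyloxy]phenyl}-3,7-dimethyloct-6-en-3-ol | CC(C)=CCC[C@](C)(O)CCc1cc(O[Si](C(C)C)(C(C)C)C(C)C)ccc1Br
F11 | step 14 | {[(2S)-2-methyl-2-(4-methylpent-3-en-1-yl)-3,4-dihydro-2H-chromen-6-yl]oxy}tri(propan-2-yl)silane | CC(C)=CCC[C@@]1(C)CCc2cc(O[Si](C(C)C)(C(C)C)C(C)C)ccc2O1
A1 | alternative 1 | (2S)-2-methyl-2-(4-methylpent-3-en-1-yl)-2H-chromen-6-ol | CC(C)=CCC[C@@]1(C)C=Cc2cc(O)ccc2O1
A2 | alternative 1 | pentacarbonyl(1-{[(3Z,5S)-5,9-dimethyldeca-3,8-dien-1-yn-5-yl]oxy}prop-2-en-1-ylidene)chromium | C=CC(O[C@@](C)(CCC=C(C)C)/C=C\C#C)=[Cr](=C=O)(=C=O)(=C=O)(=C=O)=C=O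
A3 | alternative 2 | (2S)-2-[2-(tert-butyldimethylsilyloxy)ethyl]-2-methyl-6-(triisopropylsilyloxy)-2H-chromene | CC(C)(C)[Si](C)(C)OCC[C@@]1(C)C=Cc2cc(O[Si](C(C)C)(C(C)C)C(C)C)ccc2O1
A4 | alternative 2 | tert-butyldimethyl{[(3S)-3-methyl-3-{4-[tri(propan-2-yl)silyloxy]phenoxy}pent-4-yn-1-yl]oxy}silane | CC(C)(C)[Si](C)(C)OCC[C@@](C)(C#C)Oc1ccc(O[Si](C(C)C)(C(C)C)C(C)C)cc1
A5 | alternative 3 | (2S)-6-bromo-2-methyl-2-(4-methylpent-3-en-1-yl)-2H-chromene | CC(C)=CCC[C@@]1(C)C=Cc2cc(Br)ccc2O1
A6 | alternative 3 | 4-bromo-1-{[(3S)-3,7-dimethylocta-1,6-dien-3-yl]oxy}-2-ethenylbenzene | CC(C)=CCC[C@@](C)(C=C)Oc1ccc(Br)cc1C=C
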